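The pyran ring is taken apart at O1–C2 and C4–C4a, through a 2H-chromene, to the mirror-symmetric resorcinol 4-prenylpinosylvin and prenal. In one operation the key step joins them: condensation at a ring-A carbon ortho to the styryl group gives an ortho-quinone methide, whose oxa-6π electrocyclization forms the O1–C2 bond. It exploits the position of C8, the prenyl-bearing carbon, between the two ring-A oxygens (O1 on C8a, the hydroxyl on C7): in the precursor both hydroxyls and both free ortho carbons are equivalent, and the prenyl group blocks the otherwise favoured site. The new C3=C4 alkene then takes up the C3 hydroxyl by catalyst-controlled epoxidation and hydride opening at C4.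

Key step: step 6

Remark: chromane numbering (O1, C2, C3, C4, C4a, C5 to C8, C8a) is used for the target and its bicyclic precursors, ring A is the benzene ring of the chromane, and the stereocenter of the target is read as 3R.

Step 1
Reactants: 1 3,5-dihydroxybenzyl alcohol; 2 chloromethyl methyl ether
Product: 3 [3,5-bis(methoxymethoxy)phenyl]methanol
Conditions: 2 (2.2 equiv), K2CO3, acetone, 0 °C to rt
Reagents that add atoms: chloromethyl methyl ether, COCCl
Why: Williamson-type O-alkylation in which K2CO3 deprotonates only the two phenols, so that the phenoxides are capped as MOM ethers (the directing groups for step 2) while the neutral benzylic alcohol should stay free.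

Step 2
Reactants: 3 [3,5-bis(methoxymethoxy)phenyl]methanol; 4 1-bromo-3-methylbut-2-ene (prenyl bromide)
Product: 6 [3,5-bis(methoxymethoxy)-4-(3-methylbut-2-en-1-yl)phenyl]methanol, via C4-lithiated lithium alkoxide 5 (not isolated)
Conditions: n-BuLi (2.3 equiv), TMEDA, THF, 0 °C; CuBr·SMe2 (0.2 equiv), 4, −20 °C to rt; H2O
Reagents that add atoms: 1-bromo-3-methylbut-2-ene, CC(C)=CCBr
Why: Directed ortho-metalation, in which the second equivalent of n-BuLi removes the ring proton flanked by both MOM ethers after the alcohol has been deprotonated, followed by copper-assisted SN2 allylation of the aryl anion to the linear prenyl arene.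

Step 3
Reactants: 6 [3,5-bis(methoxymethoxy)-4-(3-methylbut-2-en-1-yl)phenyl]methanol
Product: 7 3,5-bis(methoxymethoxy)-4-(3-methylbut-2-en-1-yl)benzaldehyde
Conditions: MnO2 (excess), CH2Cl2, rt
Reagents that add atoms: none
Why: Selective benzylic alcohol oxidation by MnO2 should stop at the aldehyde and leave the prenyl alkene and the MOM acetals untouched.

Step 4
Reactants: 7 3,5-bis(methoxymethoxy)-4-(3-methylbut-2-en-1-yl)benzaldehyde; 8 diethyl benzylphosphonate
Product: 9 1,3-bis(methoxymethoxy)-2-(3-methylbut-2-en-1-yl)-5-[(E)-2-phenylethenyl]benzene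
Conditions: 8, KOtBu, THF, 0 °C to rt
Reagents that add atoms: diethyl benzylphosphonate, CCOP(=O)(Cc1ccccc1)OCC
Why: Horner–Wadsworth–Emmons olefination, in which reversible addition of the benzylphosphonate carbanion and elimination through the anti-oxaphosphetane should give the E-stilbene.

Step 5
Reactants: 9 1,3-bis(methoxymethoxy)-2-(3-methylbut-2-en-1-yl)-5-[(E)-2-phenylethenyl]benzene
Product: 10 2-(3-methylbut-2-en-1-yl)-5-[(E)-2-phenylethenyl]benzene-1,3-diol (4-prenylpinosylvin)
Conditions: HCl (dilute), MeOH/THF, rt to 40 °C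
Reagents that add atoms: none
Why: Acid-catalysed acetal exchange with methanol frees both phenols, and dilute acid near room temperature should be too mild to add a phenol across the prenyl alkene.

Step 6
Reactants: 10 2-(3-methylbut-2-en-1-yl)-5-[(E)-2-phenylethenyl]benzene-1,3-diol; 11 3-methylbut-2-enal (prenal)
Product: 13 2,2-dimethyl-8-(3-methylbut-2-en-1-yl)-5-[(E)-2-phenylethenyl]-2H-chromen-7-ol, via ortho-quinone methide 12 (not isolated)
Conditions: 11 (1.1 equiv), ethylenediammonium diacetate (20 mol%), toluene, reflux
Reagents that add atoms: 3-methylbut-2-enal, CC(C)=CC=O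
Why: The iminium ion formed from 11 and the amine catalyst is attacked by a ring-A carbon ortho to a hydroxyl (Knoevenagel-type C-alkylation that forms C4–C4a), and loss of the amine gives the ortho-quinone methide 12, a 1-oxatriene. Thermal disrotatory oxa-6π electrocyclization of 12 then forms the O1–C2 bond and restores the aromaticity of ring A; the closest known reaction type is the formal [3+3] chromene annulation of resorcinols with enals. The pyran ring therefore closes in a pericyclic six-electron mode, driven by rearomatization. No stereocenter is formed, since C2 carries two methyl groups. The selectivity needed is constitutional (reaction at the carbon ortho to the styryl group and at one hydroxyl only): the mirror symmetry of 10 makes both free ortho carbons and both hydroxyls equivalent and the prenyl group blocks the carbon between the oxygens, while limiting 11, together with the loss of styryl conjugation that a second annulation at C6 would cost, should hold the reaction at the mono-pyran.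

Step 7
Reactants: 13 2,2-dimethyl-8-(3-methylbut-2-en-1-yl)-5-[(E)-2-phenylethenyl]-2H-chromen-7-ol; 14 pivaloyl chloride
Product: 15 2,2-dimethyl-8-(3-methylbut-2-en-1-yl)-5-[(E)-2-phenylethenyl]-2H-chromen-7-yl 2,2-dimethylpropanoate
Conditions: 14, Et3N, DMAP (cat.), CH2Cl2, 0 °C to rt
Reagents that add atoms: pivaloyl chloride, CC(C)(C)C(=O)Cl
Why: DMAP-catalysed acylation gives a pivalate that shields the phenol and ring A from the oxidant of step 8, withstands basic hypochlorite and is removed by the hydride of step 9.

Step 8
Reactants: 15 2,2-dimethyl-8-(3-methylbut-2-en-1-yl)-5-[(E)-2-phenylethenyl]-2H-chromen-7-yl 2,2-dimethylpropanoate; 16 sodium hypochlorite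
Product: 17 (3R,4R)-3,4-epoxy-2,2-dimethyl-8-(3-methylbut-2-en-1-yl)-5-[(E)-2-phenylethenyl]chroman-7-yl 2,2-dimethylpropanoate
Conditions: (R,R)-[N,N'-bis(3,5-di-tert-butylsalicylidene)cyclohexane-1,2-diaminato]MnCl (4 mol%), 4-phenylpyridine N-oxide, aq. NaOCl (pH 11.3), CH2Cl2, 0 °C; filtration through basic alumina, product used directly
Reagents that add atoms: sodium hypochlorite, [Na+].[O-]Cl
Why: Jacobsen–Katsuki epoxidation, in which the oxo(salen)manganese oxidant approaches cis-disubstituted aryl-conjugated alkenes side-on, so that the (R,R)-complex should set C3 and C4 as R by catalyst control on this 2,2-dimethylchromene, while the isolated trisubstituted prenyl alkene and the trans-stilbene alkene are expected to react much more slowly.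

Step 9
Reactants: 17 (3R,4R)-3,4-epoxy-2,2-dimethyl-8-(3-methylbut-2-en-1-yl)-5-[(E)-2-phenylethenyl]chroman-7-yl 2,2-dimethylpropanoate
Product: 18 (3R)-2,2-dimethyl-8-(3-methylbut-2-en-1-yl)-5-[(E)-2-phenylethenyl]chromane-3,7-diol
Conditions: LiAlH4, THF, 0 °C to rt; H2O/NaOH work-up
Reagents that add atoms: none
Why: Hydride should open the epoxide at the benzylic C4 (C3 is shielded by the quaternary C2 and C4–O cleavage is assisted by O1), so the C3–O bond and its R configuration are untouched, and the same reagent cleaves the pivalate (epoxide and ester reduction by LiAlH4).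

Compound list
1 | 3,5-dihydroxybenzyl alcohol | OCc1cc(O)cc(O)c1 | starting material
2 | chloromethyl methyl ether | COCCl | starting material
3 | [3,5-bis(methoxymethoxy)phenyl]methanol | COCOc1cc(CO)cc(OCOC)c1 | intermediate
4 | 1-bromo-3-methylbut-2-ene (prenyl bromide) | CC(C)=CCBr | starting material
5 | lithium [4-lithio-3,5-bis(methoxymethoxy)phenyl]methanolate | [Li]OCc1cc(OCOC)c([Li])c(OCOC)c1 | intermediate
6 | [3,5-bis(methoxymethoxy)-4-(3-methylbut-2-en-1-yl)phenyl]methanol | COCOc1cc(CO)cc(OCOC)c1CC=C(C)C | intermediate
7 | 3,5-bis(methoxymethoxy)-4-(3-methylbut-2-en-1-yl)benzaldehyde | COCOc1cc(C=O)cc(OCOC)c1CC=C(C)C | intermediate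
8 | diethyl benzylphosphonate | CCOP(=O)(Cc1ccccc1)OCC | starting material
9 | 1,3-bis(methoxymethoxy)-2-(3-methylbut-2-en-1-yl)-5-[(E)-2-phenylethenyl]benzene | COCOc1cc(/C=C/c2ccccc2)cc(OCOC)c1CC=C(C)C | intermediate
10 | 2-(3-methylbut-2-en-1-yl)-5-[(E)-2-phenylethenyl]benzene-1,3-diol (4-prenylpinosylvin) | CC(C)=CCc1c(O)cc(/C=C/c2ccccc2)cc1O | intermediate
11 | 3-methylbut-2-enal (prenal) | CC(C)=CC=O | starting material
12 | (6Z)-3-hydroxy-2-(3-methylbut-2-en-1-yl)-6-(3-methylbut-2-en-1-ylidene)-5-[(E)-2-phenylethenyl]cyclohexa-2,4-dien-1-one (ortho-quinone methide) | CC(C)=CCC1=C(O)C=C(/C=C/c2ccccc2)/C(=C/C=C(C)C)C1=O | intermediate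
13 | 2,2-dimethyl-8-(3-methylbut-2-en-1-yl)-5-[(E)-2-phenylethenyl]-2H-chromen-7-ol | CC(C)=CCc1c(O)cc(/C=C/c2ccccc2)c2c1OC(C)(C)C=C2 | intermediate
14 | pivaloyl chloride | CC(C)(C)C(=O)Cl | starting material
15 | 2,2-dimethyl-8-(3-methylbut-2-en-1-yl)-5-[(E)-2-phenylethenyl]-2H-chromen-7-yl 2,2-dimethylpropanoate | CC(C)=CCc1c(OC(=O)C(C)(C)C)cc(/C=C/c2ccccc2)c2c1OC(C)(C)C=C2 | intermediate
16 | sodium hypochlorite | [Na+].[O-]Cl | starting material
17 | (3R,4R)-3,4-epoxy-2,2-dimethyl-8-(3-methylbut-2-en-1-yl)-5-[(E)-2-phenylethenyl]chroman-7-yl 2,2-dimethylpropanoate | CC(C)=CCc1c(OC(=O)C(C)(C)C)cc(/C=C/c2ccccc2)c2c1OC(C)(C)[C@@H]1O[C@H]21 | intermediate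
18 | (3R)-2,2-dimethyl-8-(3-methylbut-2-en-1-yl)-5-[(E)-2-phenylethenyl]chromane-3,7-diol | CC(C)=CCc1c(O)cc(/C=C/c2ccccc2)c2c1OC(C)(C)[C@H](O)C2 | target

Total step count: 9
Longest linear sequence: 9 steps (1 to 18)

Steps most likely to fail

Step 8. The facial selectivity may be lowered by the styryl group peri to C4, and the electron-rich benzylic epoxide may open during the reaction or on isolation. The fallback sets out from 17, of whatever enantiomeric purity, and comes back to the route at 18; it sets C3 by reagent-controlled ketone reduction instead of alkene face selection. Crude 17 would be isomerized with InCl3 (cat.) in THF (Meinwald rearrangement: C4–O ionization and 1,2-hydride shift from C3) to the ketone 2,2-dimethyl-8-(3-methylbut-2-en-1-yl)-3-oxo-5-[(E)-2-phenylethenyl]chroman-7-yl 2,2-dimethylpropanoate F1. Corey–Bakshi–Shibata reduction of F1 with (S)-1-methyl-3,3-diphenyltetrahydro-1H,3H-pyrrolo[1,2-c][1,3,2]oxazaborole (cat.) and catecholborane in toluene at −78 °C, with the quaternary C2 as the large group, should give (3R)-3-hydroxy-2,2-dimethyl-8-(3-methylbut-2-en-1-yl)-5-[(E)-2-phenylethenyl]chroman-7-yl 2,2-dimethylpropanoate F2. Methanolysis of the pivalate of F2 (NaOMe, MeOH, rt) would then give 18.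

Step 6. A second annulation at C6 of the product, or oligomerization of prenal, may consume material before the mono-pyran accumulates. The fallback sets out from 10 and comes back at 13; it makes the C4–C4a bond by an intramolecular sigmatropic shift instead of an intermolecular condensation. Mono-O-alkylation of 10 with 3-chloro-3-methylbut-1-yne (K2CO3, KI, CuI cat., acetone, reflux) would give the aryl propargyl ether 2-(3-methylbut-2-en-1-yl)-3-[(2-methylbut-3-yn-2-yl)oxy]-5-[(E)-2-phenylethenyl]phenol F3, which is purified from diol and bis-ether. Heating F3 in o-xylene at 140 °C should bring about aromatic Claisen rearrangement to the only free ortho carbon, enolization and [1,5]-hydrogen shift to the same ortho-quinone methide 12, and the same oxa-6π closure to 13.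

Step 2. Allylation may occur with SN2′ regiochemistry (1,1-dimethylallyl isomer) or at the alkoxide oxygen, or the ring metalation may stay incomplete. The fallback sets out from 3 and comes back at 6; it separates metalation from C–C bond formation. The dianion 5 would be quenched with iodine (THF, −78 °C) to give the aryl iodide [4-iodo-3,5-bis(methoxymethoxy)phenyl]methanol F4. Stille coupling of F4 with tributyl(3-methylbut-2-en-1-yl)stannane (Pd(PPh3)4, CuI cat., DMF, 80 °C) should then deliver the linear prenyl arene 6.

Further compounds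
F1 | step 8 | 2,2-dimethyl-8-(3-methylbut-2-en-1-yl)-3-oxo-5-[(E)-2-phenylethenyl]chroman-7-yl 2,2-dimethylpropanoate | CC(C)=CCc1c(OC(=O)C(C)(C)C)cc(/C=C/c2ccccc2)c2c1OC(C)(C)C(=O)C2
F2 | step 8 | (3R)-3-hydroxy-2,2-dimethyl-8-(3-methylbut-2-en-1-yl)-5-[(E)-2-phenylethenyl]chroman-7-yl 2,2-dimethylpropanoate | CC(C)=CCc1c(OC(=O)C(C)(C)C)cc(/C=C/c2ccccc2)c2c1OC(C)(C)[C@H](O)C2
F3 | step 6 | 2-(3-methylbut-2-en-1-yl)-3-[(2-methylbut-3-yn-2-yl)oxy]-5-[(E)-2-phenylethenyl]phenol | CC(C)=CCc1c(O)cc(/C=C/c2ccccc2)cc1OC(C)(C)C#C
F4 | step 2 | [4-iodo-3,5-bis(methoxymethoxy)phenyl]methanol | COCOc1cc(CO)cc(OCOC)c1I
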